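**Retrosynthetic overview**
1. Target 28 comes from bis-allylic diol 27 by a final double oxidation. 27 comes from PMB acetal 24 by DDQ cleavage, acetylation with retention at C1, and desilylation.
2. The cycloheptene ring (C8=C9) is closed by ring-closing metathesis of diene 23; it is the last ring formed.
3. The dihydropyran ring and the C1/C9a/C4a triad come from one proposed new step: a chromium-catalysed inverse-electron-demand oxa-Diels–Alder of cyclopropyl enal 11 with (Z)-enol ether 19.
4. Enal 11 comes from cyclopropane lactone 1 (chiral pool, supplies C5 and C6) by lactol vinylation and Knoevenagel homologation. Enol ether 19 comes from 4-methoxybenzyl alcohol and silyloxyacetaldehyde.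
5. Ring order: cyclopropane (bought), then dihydropyran (cycloaddition), then cycloheptene (metathesis).

**Assumptions**
- Lactone 1 is taken as a commercial single enantiomer.
- Two carbinol carbons (the C–OTBS carbon made in step 2 and the C–OTES carbon of 19) are carried as epimer mixtures and written without configuration. Both become sp2 later (steps 15 and 21).
- Locants for tricycles 24–28 follow cyclohepta[c]pyran: C1 (acetal), O2, C3, C4, C4a, C5, C6, C7, C8, C9, C9a. The CMe2 carbon bridges C5 and C6 (the cyclopropane).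

**Route**

Step 1
Reactants: 1 (1S,5R)-6,6-dimethyl-3-oxabicyclo[3.1.0]hexan-2-one
Product: 2 (1S,5R)-6,6-dimethyl-3-oxabicyclo[3.1.0]hexan-2-ol (lactol; both anomers)
Conditions: i-Bu2AlH (1.1 equiv), CH2Cl2, −78 °C; aq. potassium sodium tartrate
Reagents that add atoms: none
Why: Partial lactone reduction stops at the lactol because the aluminium hemiacetal is stable at −78 °C; the cyclopropane stereocentres are not touched.

Step 2
Reactants: 2 (1S,5R)-6,6-dimethyl-3-oxabicyclo[3.1.0]hexan-2-ol
Product: 3 1-[(1S,3R)-3-(hydroxymethyl)-2,2-dimethylcyclopropyl]prop-2-en-1-ol (carbinol epimers)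
Conditions: CH2=CHMgBr (3 equiv), THF, 0 °C → rt; aq. NH4Cl
Reagents that add atoms: vinylmagnesium bromide, C=C[Mg]Br
Why: Grignard addition to the ring-opened hydroxy-aldehyde form of the lactol gives the 1,4-diol; the new carbinol centre is an inconsequential epimer mixture because it becomes the C7 ketone in step 21.

Step 3
Reactants: 3 1-[(1S,3R)-3-(hydroxymethyl)-2,2-dimethylcyclopropyl]prop-2-en-1-ol
Product: 4 tert-butyl({(1R,3S)-3-[1-(tert-butyldimethylsilyloxy)prop-2-en-1-yl]-2,2-dimethylcyclopropyl}methoxy)dimethylsilane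
Conditions: TBSOTf (2.4 equiv), 2,6-lutidine, CH2Cl2, −78 → 0 °C
Reagents that add atoms: tert-butyldimethylsilyl trifluoromethanesulfonate, CC(C)(C)[Si](C)(C)OS(=O)(=O)C(F)(F)F
Why: Exhaustive O-silylation with the silyl triflate and a hindered base protects both hydroxyls, including the hindered secondary allylic one.

Step 4
Reactants: 4 bis-TBS ether
Product: 5 {(1R,3S)-3-[1-(tert-butyldimethylsilyloxy)prop-2-en-1-yl]-2,2-dimethylcyclopropyl}methanol
Conditions: HF·pyridine, pyridine, THF, 0 °C
Reagents that add atoms: none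
Why: Selective desilylation works because the primary silyl ether is cleaved much faster than the hindered secondary allylic one under buffered HF.

Step 5
Reactants: 5 primary alcohol
Product: 6 (1R,3S)-3-[1-(tert-butyldimethylsilyloxy)prop-2-en-1-yl]-2,2-dimethylcyclopropane-1-carbaldehyde
Conditions: Dess–Martin periodinane, pyridine, CH2Cl2, 0 °C → rt
Reagents that add atoms: none
Why: Buffered Dess–Martin oxidation gives the aldehyde without epimerising the cis-cyclopropane, whose α-C–H is hard to enolise.

Step 6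
Reactants: 6 cyclopropanecarbaldehyde; 7 dimethyl malonate
Product: 8 dimethyl 2-({(1R,3S)-3-[1-(tert-butyldimethylsilyloxy)prop-2-en-1-yl]-2,2-dimethylcyclopropyl}methylidene)propanedioate
Conditions: piperidine (0.2 equiv), AcOH (0.2 equiv), 4 Å MS, toluene, 40 °C
Reagents that add atoms: none
Why: Knoevenagel condensation of a non-enolisable-type aldehyde with a symmetric malonate creates no alkene-geometry problem and leaves the cyclopropane configuration intact.

Step 7
Reactants: 8 alkylidene malonate
Product: 9 2-({(1R,3S)-3-[1-(tert-butyldimethylsilyloxy)prop-2-en-1-yl]-2,2-dimethylcyclopropyl}methylidene)propane-1,3-diol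
Conditions: i-Bu2AlH (5 equiv), CH2Cl2/toluene, −78 → −20 °C; aq. potassium sodium tartrate
Reagents that add atoms: none
Why: 1,2-Reduction of both conjugated esters by i-Bu2AlH converts the alkylidene malonate into the 2-alkylidene-1,3-diol.

Step 8
Reactants: 9 2-alkylidene-1,3-diol
Product: 10 (E)-3-{(1R,3S)-3-[1-(tert-butyldimethylsilyloxy)prop-2-en-1-yl]-2,2-dimethylcyclopropyl}-2-(hydroxymethyl)prop-2-enal
Conditions: activated MnO2 (15 equiv), CH2Cl2, rt
Reagents that add atoms: none
Why: Allylic oxidation on the MnO2 surface should take the less hindered hydroxymethyl (trans to the cyclopropyl), and the enal formed deactivates the second allylic alcohol, so the reaction stops at the (E)-mono-aldehyde (any Z isomer is removed by chromatography).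

Step 9
Reactants: 10 (E)-hydroxymethyl enal
Product: 11 (E)-3-{(1R,3S)-3-[1-(tert-butyldimethylsilyloxy)prop-2-en-1-yl]-2,2-dimethylcyclopropyl}-2-formylprop-2-en-1-yl acetate
Conditions: AcCl, 2,6-lutidine, CH2Cl2, −20 °C
Reagents that add atoms: acetyl chloride, CC(=O)Cl
Why: O-Acylation with a non-nucleophilic base installs the final C4 acetoxymethyl group while avoiding amine attack on the allylic-acetate-type enal.

Step 10
Reactants: 12 4-methoxybenzyl alcohol
Product: 13 1-[(ethenyloxy)methyl]-4-methoxybenzene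
Conditions: ethyl vinyl ether (solvent), Pd(OAc)2 (2 mol %), 1,10-phenanthroline (2 mol %), rt
Reagents that add atoms: ethyl vinyl ether, C=COCC
Why: Palladium-catalysed transfer vinylation (vinyl ether exchange) converts the alcohol into its vinyl ether, driven by the excess of ethyl vinyl ether.

Step 11
Reactants: 13 4-methoxybenzyl vinyl ether
Product: 15 1-{[(Z)-2-bromoethenyl]oxymethyl}-4-methoxybenzene, via dibromo ether 14 (not isolated)
Conditions: Br2 (1.0 equiv), CH2Cl2, −78 °C; then Et3N (2.5 equiv), −78 °C → rt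
Reagents that add atoms: bromine, BrBr
Why: Bromine addition to the enol ether followed by amine-induced dehydrobromination through the α-bromo ether gives the 2-bromovinyl ether with the Z isomer predominating (E isomer removed).

Step 12
Reactants: 15 (Z)-2-bromovinyl PMB ether; 16 (tert-butyldimethylsilyloxy)acetaldehyde
Product: 19 rac-(Z)-1-(tert-butyldimethylsilyloxy)-4-[(4-methoxybenzyl)oxy]-2-(triethylsilyloxy)but-3-ene, via vinyllithium 17 (not isolated), via lithium alkoxide 18 (not isolated)
Conditions: t-BuLi (2.0 equiv), Et2O, −78 °C; 16, −78 °C; Et3SiCl, −78 °C → rt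
Reagents that add atoms: chlorotriethylsilane, CC[Si](Cl)(CC)CC
Why: Bromine–lithium exchange keeps the Z geometry of the configurationally stable cis-alkoxyvinyllithium, 1,2-addition to the aldehyde gives the allylic alkoxide, and in situ silylation gives a non-conjugated enol ether that can only react through its enol-ether bond.

Step 13
Reactants: 11 (E)-acetoxymethyl cyclopropyl enal; 19 rac-(Z)-enol ether
Product: 20 {(2R,3R,4R)-3-[2-(tert-butyldimethylsilyloxy)-1-(triethylsilyloxy)ethyl]-4-{(1R,3S)-3-[1-(tert-butyldimethylsilyloxy)prop-2-en-1-yl]-2,2-dimethylcyclopropyl}-2-[(4-methoxybenzyl)oxy]-3,4-dihydro-2H-pyran-5-yl}methyl acetate (2,3,4-all-cis)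
Conditions: CrCl(C27H29NO2) [chloro chromium complex of the Schiff base from (1R,2S)-1-amino-2-indanol and 3-(1-adamantyl)-2-hydroxy-5-methylbenzaldehyde] (10 mol %), enol ether in threefold excess (unreacted excess recovered on chromatography), 4 Å MS, minimal t-BuOMe, rt, 72 h
Reagents that add atoms: none
Why: Proposed new method: a reagent-controlled, doubly stereodifferentiating inverse-electron-demand oxa-Diels–Alder (a [4+2] addition that keeps every atom of both partners in the adduct) in which the trivalent chromium Lewis acid binds the formyl oxygen of the s-cis enal and lowers the oxadiene LUMO, and the internal (Z)-enol ether adds through the endo transition state (alkoxy group under the oxadiene) with its β-carbon bonding to the enal β-carbon and its acetal carbon to oxygen, so that PMB-oxy, side chain and cyclopropyl come out all-cis (C2 and C3 from the Z geometry and endo approach, C4 from catalyst shielding that leaves only the Si face of the enal β-carbon open and overrides the small bias of the A(1,3)-locked vinylcyclopropane); both enantiomers of racemic 19 are usable because its carbinol centre is destroyed in step 15; the closest known reaction type is the chromium Schiff-base-catalysed inverse-demand oxa-Diels–Alder of simple enals with ethyl vinyl ether, which has not been shown for a fully α,β-disubstituted chiral enal carrying an allylic acetate or for an internal γ-silyloxy (Z)-enol ether.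

Step 14
Reactants: 20 all-cis dihydropyran
Product: 21 {(2R,3R,4R)-3-[2-(tert-butyldimethylsilyloxy)-1-hydroxyethyl]-4-{(1R,3S)-3-[1-(tert-butyldimethylsilyloxy)prop-2-en-1-yl]-2,2-dimethylcyclopropyl}-2-[(4-methoxybenzyl)oxy]-3,4-dihydro-2H-pyran-5-yl}methyl acetate
Conditions: HF·pyridine, pyridine, THF, −20 → 0 °C
Reagents that add atoms: none
Why: Selective desilylation removes the triethylsilyl ether, which is far more labile than the two TBS ethers, under buffered conditions that spare the acetal, enol ether and acetate.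

Step 15
Reactants: 21 secondary alcohol
Product: 22 {(2R,3S,4R)-3-[(tert-butyldimethylsilyloxy)acetyl]-4-{(1R,3S)-3-[1-(tert-butyldimethylsilyloxy)prop-2-en-1-yl]-2,2-dimethylcyclopropyl}-2-[(4-methoxybenzyl)oxy]-3,4-dihydro-2H-pyran-5-yl}methyl acetate
Conditions: Dess–Martin periodinane, pyridine, CH2Cl2, 0 °C
Reagents that add atoms: none
Why: Buffered Dess–Martin oxidation gives the α-silyloxy ketone without epimerising the adjacent ring carbon (the descriptor at C3 changes only through CIP priorities).

Step 16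
Reactants: 22 ketone
Product: 23 {(2R,3R,4R)-3-[3-(tert-butyldimethylsilyloxy)prop-1-en-2-yl]-4-{(1R,3S)-3-[1-(tert-butyldimethylsilyloxy)prop-2-en-1-yl]-2,2-dimethylcyclopropyl}-2-[(4-methoxybenzyl)oxy]-3,4-dihydro-2H-pyran-5-yl}methyl acetate
Conditions: Cp2Ti(μ-CH2)(μ-Cl)AlMe2 (1.2 equiv), pyridine, THF, −40 → 0 °C
Reagents that add atoms: Tebbe reagent, C[Al-]1(C)C[Ti](C2C=CC=C2)(C2C=CC=C2)[Cl+]1
Why: Tebbe methylenation is non-basic, so the epimerisable α-centre and the β-alkoxy acetal survive, and at low temperature the ketone reacts much faster than the acetate.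

Step 17
Reactants: 23 diene
Product: 24 [(1R,4aR,5R,6S,9aR)-7-(tert-butyldimethylsilyloxy)-9-[(tert-butyldimethylsilyloxy)methyl]-1-[(4-methoxybenzyl)oxy]-5,6-(propane-2,2-diyl)-1,4a,5,6,7,9a-hexahydrocyclohepta[c]pyran-4-yl]methyl acetate
Conditions: second-generation Grubbs catalyst RuCl2(=CHPh)(PCy3)(H2IMes) (10 mol %), CH2Cl2 (0.002 M), 40 °C
Reagents that add atoms: none
Why: Ring-closing metathesis between the vinyl carbinol and the 1,1-disubstituted alkene forms the trisubstituted cycloheptene; the cis arrangement of the two arms on the pyran and on the cyclopropane preorganises the closure, and the trisubstituted enol ether is inert to the ruthenium carbene.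

Step 18
Reactants: 24 tricyclic PMB acetal
Product: 25 [(1R,4aR,5R,6S,9aR)-7-(tert-butyldimethylsilyloxy)-9-[(tert-butyldimethylsilyloxy)methyl]-1-hydroxy-5,6-(propane-2,2-diyl)-1,4a,5,6,7,9a-hexahydrocyclohepta[c]pyran-4-yl]methyl acetate
Conditions: DDQ (1.5 equiv), CH2Cl2/pH 7 phosphate buffer (10:1), 0 °C
Reagents that add atoms: none
Why: Oxidative cleavage of the 4-methoxybenzyl acetal proceeds by benzylic hydride abstraction and hydrolysis at the benzylic carbon, so the C1–O bond and its configuration are kept and no acid touches the enol ether.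

Step 19
Reactants: 25 lactol
Product: 26 [(1S,4aR,5R,6S,9aR)-1-acetoxy-7-(tert-butyldimethylsilyloxy)-9-[(tert-butyldimethylsilyloxy)methyl]-5,6-(propane-2,2-diyl)-1,4a,5,6,7,9a-hexahydrocyclohepta[c]pyran-4-yl]methyl acetate
Conditions: Ac2O, pyridine, DMAP (cat.), CH2Cl2, −20 °C, directly after step 18
Reagents that add atoms: acetic anhydride, CC(=O)OC(C)=O
Why: Low-temperature O-acylation of the lactol is faster than mutarotation and so retains the C1 configuration set in step 13; the axial acetate is also the anomer favoured by the anomeric effect.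

Step 20
Reactants: 26 diacetate
Product: 27 [(1S,4aR,5R,6S,9aR)-1-acetoxy-7-hydroxy-9-(hydroxymethyl)-5,6-(propane-2,2-diyl)-1,4a,5,6,7,9a-hexahydrocyclohepta[c]pyran-4-yl]methyl acetate
Conditions: Et3N·3HF, THF/MeCN, rt
Reagents that add atoms: none
Why: Near-neutral fluoride desilylation removes both TBS ethers while sparing the anomeric and allylic acetates.

Step 21
Reactants: 27 bis-allylic diol
Product: 28 [(1S,4aR,5R,6S,9aR)-1-acetoxy-9-formyl-7-oxo-5,6-(propane-2,2-diyl)-1,4a,5,6,7,9a-hexahydrocyclohepta[c]pyran-4-yl]methyl acetate (target)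
Conditions: Dess–Martin periodinane (3 equiv), pyridine, CH2Cl2, 0 °C → rt
Reagents that add atoms: none
Why: One buffered Dess–Martin oxidation converts the secondary allylic alcohol into the C7 ketone and the primary allylic alcohol into the C9 aldehyde, releasing the sensitive 4-oxo-enal only in the last step.

**Compound list**
1 | (1S,5R)-6,6-dimethyl-3-oxabicyclo[3.1.0]hexan-2-one | O=C1OC[C@@H]2[C@H]1C2(C)C | starting material
2 | (1S,5R)-6,6-dimethyl-3-oxabicyclo[3.1.0]hexan-2-ol (anomers) | OC1OC[C@@H]2[C@H]1C2(C)C | intermediate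
3 | 1-[(1S,3R)-3-(hydroxymethyl)-2,2-dimethylcyclopropyl]prop-2-en-1-ol (carbinol epimers) | C=CC(O)[C@H]1[C@@H](CO)C1(C)C | intermediate
4 | bis-TBS ether of 3 | C=CC(O[Si](C)(C)C(C)(C)C)[C@H]1[C@@H](CO[Si](C)(C)C(C)(C)C)C1(C)C | intermediate
5 | {(1R,3S)-3-[1-(TBS-oxy)prop-2-en-1-yl]-2,2-dimethylcyclopropyl}methanol | C=CC(O[Si](C)(C)C(C)(C)C)[C@H]1[C@@H](CO)C1(C)C | intermediate
6 | (1R,3S)-3-[1-(TBS-oxy)prop-2-en-1-yl]-2,2-dimethylcyclopropane-1-carbaldehyde | C=CC(O[Si](C)(C)C(C)(C)C)[C@H]1[C@@H](C=O)C1(C)C | intermediate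
7 | dimethyl malonate | COC(=O)CC(=O)OC | starting material
8 | dimethyl 2-(cyclopropylmethylidene)propanedioate derivative of 6 | C=CC(O[Si](C)(C)C(C)(C)C)[C@H]1[C@@H](C=C(C(=O)OC)C(=O)OC)C1(C)C | intermediate
9 | 2-(cyclopropylmethylidene)propane-1,3-diol derivative | C=CC(O[Si](C)(C)C(C)(C)C)[C@H]1[C@@H](C=C(CO)CO)C1(C)C | intermediate
10 | (E)-3-cyclopropyl-2-(hydroxymethyl)prop-2-enal derivative | C=CC(O[Si](C)(C)C(C)(C)C)[C@H]1[C@@H](/C=C(\CO)C=O)C1(C)C | intermediate
11 | (E)-3-cyclopropyl-2-formylprop-2-en-1-yl acetate derivative | C=CC(O[Si](C)(C)C(C)(C)C)[C@H]1[C@@H](/C=C(\COC(C)=O)C=O)C1(C)C | intermediate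
12 | 4-methoxybenzyl alcohol | COc1ccc(CO)cc1 | starting material
13 | 1-[(ethenyloxy)methyl]-4-methoxybenzene | COc1ccc(COC=C)cc1 | intermediate
14 | 1-[(1,2-dibromoethoxy)methyl]-4-methoxybenzene | COc1ccc(COC(Br)CBr)cc1 | intermediate
15 | 1-{[(Z)-2-bromoethenyl]oxymethyl}-4-methoxybenzene | COc1ccc(CO/C=C\Br)cc1 | intermediate
16 | (tert-butyldimethylsilyloxy)acetaldehyde | O=CCO[Si](C)(C)C(C)(C)C | starting material
17 | (Z)-2-[(4-methoxybenzyl)oxy]ethenyllithium | COc1ccc(CO/C=C\[Li])cc1 | intermediate
18 | lithium (Z)-1-(TBS-oxy)-4-[(4-methoxybenzyl)oxy]but-3-en-2-olate | COc1ccc(CO/C=C\C([O-])CO[Si](C)(C)C(C)(C)C)cc1.[Li+] | intermediate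
19 | rac-(Z)-1-(TBS-oxy)-4-[(4-methoxybenzyl)oxy]-2-(triethylsilyloxy)but-3-ene | COc1ccc(CO/C=C\C(O[Si](CC)(CC)CC)CO[Si](C)(C)C(C)(C)C)cc1 | intermediate
20 | all-cis (2R,3R,4R) dihydropyran, 3-[2-(TBS-oxy)-1-(TES-oxy)ethyl] | CC(=O)OCC1=CO[C@@H](OCc2ccc(OC)cc2)[C@@H](C(O[Si](CC)(CC)CC)CO[Si](C)(C)C(C)(C)C)[C@H]1[C@@H]3[C@H](C(O[Si](C)(C)C(C)(C)C)C=C)C3(C)C | intermediate
21 | all-cis dihydropyran, 3-[2-(TBS-oxy)-1-hydroxyethyl] | CC(=O)OCC1=CO[C@@H](OCc2ccc(OC)cc2)[C@@H](C(O)CO[Si](C)(C)C(C)(C)C)[C@H]1[C@@H]3[C@H](C(O[Si](C)(C)C(C)(C)C)C=C)C3(C)C | intermediate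
22 | all-cis dihydropyran, 3-[(TBS-oxy)acetyl] | CC(=O)OCC1=CO[C@@H](OCc2ccc(OC)cc2)[C@@H](C(=O)CO[Si](C)(C)C(C)(C)C)[C@H]1[C@@H]3[C@H](C(O[Si](C)(C)C(C)(C)C)C=C)C3(C)C | intermediate
23 | all-cis dihydropyran, 3-[3-(TBS-oxy)prop-1-en-2-yl] | CC(=O)OCC1=CO[C@@H](OCc2ccc(OC)cc2)[C@@H](C(=C)CO[Si](C)(C)C(C)(C)C)[C@H]1[C@@H]3[C@H](C(O[Si](C)(C)C(C)(C)C)C=C)C3(C)C | intermediate
24 | tricyclic PMB acetal (1R,4aR,5R,6S,9aR), 7-OTBS, 9-CH2OTBS | CC(=O)OCC1=CO[C@@H](OCc4ccc(OC)cc4)[C@H]2C(CO[Si](C)(C)C(C)(C)C)=CC(O[Si](C)(C)C(C)(C)C)[C@H]3[C@@H]([C@@H]12)C3(C)C | intermediate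
25 | tricyclic lactol (1R,4aR,5R,6S,9aR) | CC(=O)OCC1=CO[C@@H](O)[C@H]2C(CO[Si](C)(C)C(C)(C)C)=CC(O[Si](C)(C)C(C)(C)C)[C@H]3[C@@H]([C@@H]12)C3(C)C | intermediate
26 | tricyclic diacetate (1S,4aR,5R,6S,9aR), bis-TBS | CC(=O)OCC1=CO[C@@H](OC(C)=O)[C@H]2C(CO[Si](C)(C)C(C)(C)C)=CC(O[Si](C)(C)C(C)(C)C)[C@H]3[C@@H]([C@@H]12)C3(C)C | intermediate
27 | tricyclic diacetate diol (1S,4aR,5R,6S,9aR) | CC(=O)OCC1=CO[C@@H](OC(C)=O)[C@H]2C(CO)=CC(O)[C@H]3[C@@H]([C@@H]12)C3(C)C | intermediate
28 | CNP0263020.2, [(1S,4aR,5R,6S,9aR)-1-acetoxy-9-formyl-7-oxo-5,6-(propane-2,2-diyl)-1,4a,5,6,7,9a-hexahydrocyclohepta[c]pyran-4-yl]methyl acetate | CC(=O)OCC1=CO[C@@H](OC(C)=O)[C@H]2C(C=O)=CC(=O)[C@H]3[C@@H]([C@@H]12)C3(C)C | target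

**Totals and risks**
Total step count: 21. Longest linear sequence: 18 steps (steps 1–9, then 13–21); the enol ether branch is 3 steps (10–12).

The three steps most likely to fail are 13, 17 and 19.

Step 13 is the proposed new cycloaddition. The risks are low reactivity of the hindered α,β-disubstituted enal, loss of the allylic acetate, and a mismatched pairing of catalyst and cyclopropane. The fallback uses known chemistry, sets out from diol 9 together with enol ether 19, and comes back to the route at 20. Both hydroxymethyl groups of 9 are oxidised with Dess–Martin periodinane to 2-({(1R,3S)-3-[1-(tert-butyldimethylsilyloxy)prop-2-en-1-yl]-2,2-dimethylcyclopropyl}methylidene)propanedial F1. This doubly activated 1-oxadiene reacts with 19 without a catalyst at room temperature in a hetero-Diels–Alder reaction of the alkylidene-1,3-dicarbonyl type (endo, all-cis) to give the 5-formyl dihydropyran F2. Reduction with NaBH4/CeCl3 in MeOH at −78 °C gives the 5-(hydroxymethyl) dihydropyran F3, and acetylation (Ac2O, pyridine) gives 20. Facial selectivity toward the cyclopropane is then substrate-controlled, and diastereomers are separated by chromatography.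

Step 17 is the ring-closing metathesis. The risk is a sluggish reaction at the hindered 1,1-disubstituted alkene, with dimerisation through the vinyl group. The fallback sets out from ketone 22, skips 23, and comes back at 24. Ketone 22 is treated with one equivalent of the molybdenum alkylidene Mo(=CHCMe2Ph)(=N-2,6-i-Pr2C6H3)[OCMe(CF3)2]2 in benzene. Metathesis at the unhindered vinyl group gives a molybdenum alkylidene at C8, which olefinates the C9 ketone intramolecularly (known stoichiometric olefin metathesis/carbonyl olefination). This closes the same trisubstituted cycloheptene and makes no new compound, F0.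

Step 19 is the anomeric acetylation. The risk is mutarotation of lactol 25 before acylation, which would give the equatorial acetate. The fallback sets out from lactol 25 and comes back at 26. Lactol 25 is converted with Cl3CCN and K2CO3 in CH2Cl2 into the kinetically formed equatorial (1-epi) trichloroacetimidate F4. Displacement with acetic acid in CH2Cl2 at room temperature, without promoter, inverts C1 and gives the axial acetate 26 stereospecifically (known anomeric imidate/carboxylic acid substitution).

**Further compounds**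
F1 | step 13 | 2-({(1R,3S)-3-[1-(tert-butyldimethylsilyloxy)prop-2-en-1-yl]-2,2-dimethylcyclopropyl}methylidene)propanedial | C=CC(O[Si](C)(C)C(C)(C)C)[C@H]1[C@@H](C=C(C=O)C=O)C1(C)C
F2 | step 13 | all-cis 5-formyl analogue of 20 (formyl in place of acetoxymethyl) | O=CC1=CO[C@@H](OCc2ccc(OC)cc2)[C@@H](C(O[Si](CC)(CC)CC)CO[Si](C)(C)C(C)(C)C)[C@H]1[C@@H]3[C@H](C(O[Si](C)(C)C(C)(C)C)C=C)C3(C)C
F3 | step 13 | all-cis 5-(hydroxymethyl) analogue of 20 | OCC1=CO[C@@H](OCc2ccc(OC)cc2)[C@@H](C(O[Si](CC)(CC)CC)CO[Si](C)(C)C(C)(C)C)[C@H]1[C@@H]3[C@H](C(O[Si](C)(C)C(C)(C)C)C=C)C3(C)C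
F0 | step 17 | none | none
F4 | step 19 | 1-epi (equatorial) O-trichloroacetimidate of lactol 25 | CC(=O)OCC1=CO[C@H](OC(=N)C(Cl)(Cl)Cl)[C@H]2C(CO[Si](C)(C)C(C)(C)C)=CC(O[Si](C)(C)C(C)(C)C)[C@H]3[C@@H]([C@@H]12)C3(C)C
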